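## Structural features

Asterelin A (25) is an achiral macrocyclic bis(bibenzyl) made of four benzene rings: rings A and B are fused through a furan into a dibenzofuran, ring C is a 1,3,4-trisubstituted phenol and ring D is a para-phenylene. Ring A (C1 to C4, C4a, C9b) carries the free hydroxyl at C3 and, at the bay carbon C1 next to C9b, an ethylene bridge to ring D. Ring D is joined through a diaryl ether oxygen to C3' of ring C, and a second ethylene bridge runs from C1' of ring C to C7 of ring B, so that an 18-membered ring is closed through the C9b–C9a bond. There is no stereocentre and no stereogenic alkene, so no stereocentres stand next to each other and nothing stereochemical has to be controlled. The fragile groups are the two phenols and the four benzylic methylenes in the target, and the diazoketone, the acid-sensitive 1,1-disubstituted alkene and the electron-poor heteroaryl triflate in the intermediates. The real difficulty is twofold: the substitution pattern of ring A (oxygen at C3, carbon at C1 peri to ring B), which substitution of a ready-made dibenzofuran does not deliver, and the closure of a strained macrocycle that contains the flat, rigid dibenzofuran. The key step uses the fact that C3, C4 and C2 of ring A map onto a ketene carbon, a former diazomethyl carbon and a methylene terminus placed on the adjacent furan carbons C4a and C9b of a benzofuran (ring B plus furan). Wolff rearrangement forms C4–C4a, 6π-electrocyclization forms C2–C3, and tautomerization leaves the hydroxyl on C3 and the bridge on C1 by connectivity alone.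

## Logic of the disconnections

25 from 24: the two O–CH3 bonds are the last to be cut in the forward direction. Both phenols stay masked as methyl ethers because free phenols would consume hydride and titanium reagents and are easily oxidised. Nothing is gained in skeleton, but every late step runs on a neutral substrate. The demand is that the ether cleavage spares the diaryl ether and the furan C–O bonds, which carry no sp3 carbon on oxygen.

24 from 23 from 22: the bond between the two benzylic carbons of the ring B–ring C bridge is cut, by way of the alkene 23, to the dialdehyde 22. This bridge joins two unhindered positions (C7 and C1'), whereas the other bridge starts at the bay carbon C1 and is better made early in an open chain. The 18-membered ring disappears and 22 is an open-chain compound with two like functional groups that a symmetrical reductive coupling joins without differentiation. The demand is intramolecular coupling at high dilution against oligomerization and ring strain; the alkene geometry of 23 is irrelevant.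

22 from 21 from 20 from 19: no skeletal bond is cut here; the two formyl carbons go back to the ester level and the C3 methyl ether to the free phenol. Esters are chosen because they survive the amide bases, palladium couplings, diazo transfer and irradiation that precede, where aldehydes would not, and because only ring D may carry an aldehyde in step 2. The price is two redox steps, which must not touch the aryl ethers.

19 from 16 (through 18 and 17): the C2–C3 and C4–C4a bonds of ring A are cut. Ring A is removed altogether and the dibenzofuran becomes a 2,3-disubstituted benzofuran. The phenol oxygen becomes a ketone oxygen, C4 a diazomethyl carbon and C2 the methylene terminus of a 1,1-disubstituted alkene that already holds the whole ring D–O–ring C chain. The forward step demands clean 1,2-shift of the benzofuranyl group after loss of N2 and a ketene that cyclizes faster than it is captured.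

16 from 14: the C=N2 unit is cut, tracing the diazo carbon to an acetyl methyl group and not to a carboxylic acid. This is the change in the ancestry of 16: no ester has to be cleaved with acid in the presence of the 1,1-disubstituted alkene (protonation would give a tertiary cation next to a carboxyl group and invite lactonization or alkene migration), and no diazomethane is needed. The demand is selective enolization of the single enolizable carbonyl of 14 beside two non-enolizable methyl esters.

14 from 8 and 13: the bond between furan C3 (later C9b) and the internal alkene carbon (later C1) is cut. This is the convergent step: it splits the molecule into the benzofuran electrophile 13 and the alkenylboron fragment 8 of comparable size. The coupling must keep the double bond in the 1,1-disubstituted position and must not hydrolyse the activated triflate.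

13 from 12 from 9 and 10 (through 11): the furan is opened at the C2–C3 bond and at the O–CH2 bond, which leads to a salicylate-type phenol 9 and the three-carbon ketone 10. The ester at C6 of the benzofuran, para to C3a, is already in 9, so the position of the later C7 carbon is fixed by the starting material. The demand is that the condensation of 11 closes the five-membered ring at the more acidic O–CH2 position.

8 from 7 from 6: the C–B bond and then the C–O bond at the alkene carbon are cut, which reveals a methyl ketone. A 1,1-disubstituted alkenylboronate is thereby reduced to the regioselective (kinetic, methyl-side) enolization of 6. The demand is that enolization occurs at the methyl and not at the methylene group.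

6 from 5 from 3 and 4: the Cα–Cβ bond of the butanone chain is cut as an alkene. The three carbons that later become C1, C2 and the first bridge carbon come from the stabilized ylide 4, and the aldehyde 3 provides the second bridge carbon. The demand is only chemoselective hydrogenation of the enone C=C.

3 from 1 and 2: the diaryl ether C–O bond on the ring D side is cut. The formyl group of 2 activates the para fluoride for substitution by the phenol 1, and the same formyl group then serves as the handle for the chain. This direction is chosen because the ring C carbon of that ether bond has no activating group in the right position.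

## Other disconnections considered

Alternative 1: The cut is the O5–C5a bond of the furan, made as the last skeletal bond on the complete 18-membered macrocycle. The precursor would be the 2-hydroxybiaryl macrocycle A2, with a free hydroxyl at C4a, a methoxy group at C3, ring B as a para-phenylene and the ring C phenol methylated.
- Forward step: Pd(OAc)2 would be directed by the phenoxide to one of the two equivalent ortho C–H bonds of ring B. The six-membered palladacycle of divalent palladium would be oxidised by tert-butyl peroxybenzoate to tetravalent palladium, and C–O reductive elimination would give A1, which has the constitution of 24 and needs only demethylation.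
- In its favour: there is no regiochemical question, since the ortho positions of ring B are equivalent and only one hydroxyl is free. A2 is a flexible biaryl bis(bibenzyl) that can be assembled from simple arenes by one biaryl coupling and two bridge-forming reactions. No diazo compound and no photochemistry are needed.
- Against it here: the oxidation is run on the most valuable intermediate, with a perester at elevated temperature beside four benzylic methylenes and an electron-rich phenol. Palladation and reductive elimination both require rings A and B to become coplanar inside the macrocycle, so the strain of the final ring system appears in the transition state of the metal-mediated step. The C4a hydroxyl also has to be told apart from the two other oxygens by an orthogonal protecting group.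
- Comparison: in structure this alternative rigidifies last, whereas the chosen plan builds the dibenzofuran first in an open chain and leaves the strain to the macrocyclization of 22. In mechanism an organometallic C–H oxidation stands against a pericyclic sequence; on regiochemical certainty the two are equal. On step count and convergence Alternative 1 is judged the better, because rings A and B are bought as arenes and neither a benzofuran nor a diazoketone has to be made. The chosen plan is preferred because its ring-forming step is unimolecular, free of strain and free of oxidant, while a failure of the furan closure in Alternative 1 would be met only at the end.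

Alternative 2: The cut is the bond between the two benzylic carbons of the ring A–ring D bridge, formed as CH=CH.
- Forward step: dialdehyde A4, a 3-methoxydibenzofuran-1-carbaldehyde that already carries the ring B–ring C bridge, ring C, the diaryl ether and a 4-formylphenyl ring D, would be coupled by low-valent titanium from TiCl4 and zinc to the macrocyclic stilbene A3. Hydrogenation and demethylation would follow.
- In its favour: the reaction type is the same as in the chosen endgame and suits rings of this size. The ring B–ring C bibenzyl and the diaryl ether can be made early by ordinary chemistry.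
- Against it here: C1 is the bay position, peri to C9–H, so the coupling aldehyde is the most hindered carbon and the ring would be closed at its most rigid end. More important, the alternative does not say how a dibenzofuran with carbon at C1, oxygen at C3 and carbon at C7 is obtained; electrophilic substitution and lithiation of dibenzofuran address other positions, so a ring synthesis is needed in any case.
- Comparison: structurally it is a choice of macrocyclization site and not a solution for ring A. The chosen plan brings the ring A–ring D bridge in as the chain of 8, which the key step requires as the alkene substituent anyway, and closes the ring between the two unhindered aldehydes of 22. In mechanism the two are equal, and in the endgame the step count is about equal. In convergence Alternative 2 would be the better, since the large aryl ether fragment would be joined late, but it pays with extra functional-group work at C1.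

Alternative 3: The cut is again the ring B–ring C bridge, but reached by ring contraction.
- Forward step: ring closure by sulfide formation between the C7 and C1' benzylic carbons would give the 19-membered sulfide A7, and oxidation the sulfone A6. KOH and CCl4 would chlorinate an α-carbon, close the episulfone by 1,3-elimination and extrude SO2 (Ramberg–Bäcklund reaction) to give the stilbene A5, which has the constitution of 23.
- In its favour: the macrocycle is closed by SN2 C–S bond formation in a ring one atom larger and without the planar alkene, so the closure should be less sensitive to strain. The strain is introduced afterwards in an intramolecular, irreversible extrusion. No low-valent metal is used, and A7 would branch off from diol 21 of the chosen route.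
- Against it here: about four operations from 21 (dihalide, sulfide, sulfone, extrusion) stand against two in the chosen plan. The halogenating base system can over-halogenate the doubly benzylic positions and forms dichlorocarbene beside electron-rich arenes. The alkene obtained is the one a McMurry coupling would give, so nothing is gained afterwards.
- Comparison: the bond formed and the late intermediates are the same; the mechanism is ionic substitution and extrusion instead of reductive carbonyl coupling. On the reliability of the ring closure itself Alternative 3 is judged the equal or the better of the chosen plan. On step economy the chosen plan is better by about two steps, which decides for the McMurry coupling as first choice.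

Key step: step 10

Remark: a position-by-position mapping of 16 onto 19 and of 19 onto 25 (benzofuran C6 ester to C7, internal alkene carbon to C1, ketene carbon to C3) shows no inconsistency, so no structure is corrected; 12 is drawn as its enol and 23 as the Z alkene, although either geometry may form, because step 15 removes the distinction.

## Route

Step 1  
Reactants: 1 methyl 3-hydroxy-4-methoxybenzoate; 2 4-fluorobenzaldehyde  
Product: 3 methyl 3-(4-formylphenoxy)-4-methoxybenzoate  
Conditions: K2CO3, DMF, 110 °C  
Reagents that add atoms: none  
Why: Nucleophilic aromatic substitution (SNAr): the phenoxide of 1 adds para to the formyl group of 2 and expels fluoride; the methyl ester is inert to carbonate in dry DMF.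

Step 2  
Reactants: 3 methyl 3-(4-formylphenoxy)-4-methoxybenzoate; 4 1-(triphenyl-λ5-phosphanylidene)propan-2-one  
Product: 5 methyl 4-methoxy-3-{4-[(1E)-3-oxobut-1-en-1-yl]phenoxy}benzoate  
Conditions: PhMe, 90 °C  
Reagents that add atoms: none  
Why: Wittig olefination with a stabilised ylide, which reacts only with the aldehyde and should give the (E)-enone; the geometry is of no consequence because the alkene is reduced in step 3.

Step 3  
Reactants: 5 methyl 4-methoxy-3-{4-[(1E)-3-oxobut-1-en-1-yl]phenoxy}benzoate  
Product: 6 methyl 4-methoxy-3-[4-(3-oxobutyl)phenoxy]benzoate  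
Conditions: H2 (1 atm), Pd/C, EtOAc, rt  
Reagents that add atoms: none  
Why: Heterogeneous catalytic hydrogenation saturates the conjugated C=C much faster than it touches the aliphatic ketone, the aryl ester or the diaryl ether.

Step 4  
Reactants: 6 methyl 4-methoxy-3-[4-(3-oxobutyl)phenoxy]benzoate  
Product: 7 methyl 4-methoxy-3-[4-(3-{[(trifluoromethyl)sulfonyl]oxy}but-3-en-1-yl)phenoxy]benzoate  
Conditions: KHMDS, THF, −78 °C; PhNTf2, −78 °C → 0 °C  
Reagents that add atoms: N-phenylbis(trifluoromethanesulfonimide), O=S(=O)(N(c1ccccc1)S(=O)(=O)C(F)(F)F)C(F)(F)F  
Why: Kinetic enolization of the methyl ketone with a hindered amide base at −78 °C removes a methyl proton, and O-sulfonylation of the less substituted enolate gives the terminal enol triflate; the non-enolizable aryl ester should not react with the silylamide at this temperature.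

Step 5  
Reactants: 7 methyl 4-methoxy-3-[4-(3-{[(trifluoromethyl)sulfonyl]oxy}but-3-en-1-yl)phenoxy]benzoate  
Product: 8 methyl 4-methoxy-3-{4-[3-(4,4,5,5-tetramethyl-1,3,2-dioxaborolan-2-yl)but-3-en-1-yl]phenoxy}benzoate  
Conditions: B2pin2, PdCl2(PPh3)2, PPh3, KOPh, PhMe, 50 °C  
Reagents that add atoms: bis(pinacolato)diboron, CC1(C)OB(OC1(C)C)B1OC(C)(C)C(C)(C)O1  
Why: Miyaura borylation: oxidative addition of the alkenyl triflate to zerovalent palladium, transmetalation with the phenoxide-activated diboron and reductive elimination; the weak base keeps 8 from cross-coupling with unreacted 7.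

Step 6  
Reactants: 9 dimethyl 2-hydroxyterephthalate; 10 chloroacetone  
Product: 12 methyl 2-acetyl-3-hydroxy-1-benzofuran-6-carboxylate, via acetonyl aryl ether 11 (not isolated)  
Conditions: K2CO3, KI (cat.), DMF, 60 °C; then t-BuOK, THF, 0 °C → rt; aq. HCl  
Reagents that add atoms: none  
Why: Williamson O-alkylation followed by Dieckmann-type (intramolecular Claisen) condensation: the more acidic O–CH2–C=O position of 11 attacks the ortho ester in a five-membered closure, and enolization to the aromatic 3-hydroxybenzofuran drives it. The remote ester, which becomes C6-CO2Me, cannot be reached.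

Step 7  
Reactants: 12 methyl 2-acetyl-3-hydroxy-1-benzofuran-6-carboxylate  
Product: 13 methyl 2-acetyl-3-{[(trifluoromethyl)sulfonyl]oxy}-1-benzofuran-6-carboxylate  
Conditions: Tf2O, pyridine, CH2Cl2, −20 °C → 0 °C  
Reagents that add atoms: trifluoromethanesulfonic anhydride, O=S(=O)(OS(=O)(=O)C(F)(F)F)C(F)(F)F  
Why: O-Sulfonylation of the enolic hydroxyl (a vinylogous acid) gives the heteroaryl triflate, in which the acetyl group activates the C3–O bond for oxidative addition.

Step 8  
Reactants: 8 methyl 4-methoxy-3-{4-[3-(4,4,5,5-tetramethyl-1,3,2-dioxaborolan-2-yl)but-3-en-1-yl]phenoxy}benzoate; 13 methyl 2-acetyl-3-{[(trifluoromethyl)sulfonyl]oxy}-1-benzofuran-6-carboxylate  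
Product: 14 methyl 2-acetyl-3-[4-(4-{[2-methoxy-5-(methoxycarbonyl)phenyl]oxy}phenyl)but-1-en-2-yl]-1-benzofuran-6-carboxylate  
Conditions: Pd(PPh3)4, K3PO4, dioxane/H2O, 70 °C  
Reagents that add atoms: none  
Why: Suzuki–Miyaura cross-coupling: the electron-poor triflate 13 adds readily to zerovalent palladium and the alkenyl group of 8 is transferred with the double bond kept in the 1,1-disubstituted position; phosphate is mild enough for the methyl esters.

Step 9  
Reactants: 14 methyl 2-acetyl-3-[4-(4-{[2-methoxy-5-(methoxycarbonyl)phenyl]oxy}phenyl)but-1-en-2-yl]-1-benzofuran-6-carboxylate  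
Product: 16 methyl 2-(2-diazoacetyl)-3-[4-(4-{[2-methoxy-5-(methoxycarbonyl)phenyl]oxy}phenyl)but-1-en-2-yl]-1-benzofuran-6-carboxylate, via trifluoroacetyl diketone 15 (not isolated)  
Conditions: LiHMDS, THF, −78 °C; CF3CO2CH2CF3; aq. HCl work-up; then MsN3, Et3N, H2O, MeCN, rt  
Reagents that add atoms: methanesulfonyl azide, CS(=O)(=O)N=[N+]=[N-]; 2,2,2-trifluoroethyl trifluoroacetate, O=C(OCC(F)(F)F)C(F)(F)F (its atoms stay only in intermediate 15)  
Why: Detrifluoroacetylative diazo transfer: the lithium enolate of the only enolizable carbonyl is C-trifluoroacetylated, and the 1,3-diketone 15 takes the diazo group from the sulfonyl azide while the trifluoroacetyl group leaves as the N-sulfonyl amide. No acid and no diazomethane are involved, so the 1,1-disubstituted alkene and both methyl esters should stay untouched.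

Step 10  
Reactants: 16 methyl 2-(2-diazoacetyl)-3-[4-(4-{[2-methoxy-5-(methoxycarbonyl)phenyl]oxy}phenyl)but-1-en-2-yl]-1-benzofuran-6-carboxylate  
Product: 19 methyl 3-hydroxy-1-[2-(4-{[2-methoxy-5-(methoxycarbonyl)phenyl]oxy}phenyl)ethyl]dibenzo[b,d]furan-7-carboxylate, via ketene 17 (not isolated), via cyclohexadienone 18 (not isolated)  
Conditions: hν (365 nm), PhMe (0.005 M), Ar, rt; then 80 °C  
Reagents that add atoms: none  
Why: Photoexcitation of the diazoketone expels N2 with concerted 1,2-shift of the benzofuran-2-yl group (Wolff rearrangement), which forms C4–C4a and gives ketene 17. In 17 the ketene C=C, the furan C4a=C9b bond and the C1=C2 alkene form a hexatriene whose termini are held cis on adjacent ring carbons; thermal disrotatory 6π-electrocyclization forms C2–C3 and closes ring A as a six-membered ring (dienone 18), and enolization gives phenol 19 and restores the aromatic furan. The closest known reaction type is the photochemical Wolff rearrangement of aryl diazomethyl ketones bearing an ortho alkenyl group, which gives fused phenols by the same electrocyclization, together with the related aromatic annulation through vinylketenes. No stereocentre is formed. The step needs rearrangement to win over carbene addition to the neighbouring alkene, and electrocyclization to win over dimerization or acylation of phenol already formed: direct, metal-free irradiation favours the concerted shift, the cis-fixed alkene makes ring closure unimolecular, and high dilution in a dry aprotic solvent suppresses bimolecular capture. Warming after irradiation is meant to complete the closure, whose transition state has to interrupt the furan conjugation. The positions of the hydroxyl (C3) and of the side chain (C1) follow from connectivity.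

Step 11  
Reactants: 19 methyl 3-hydroxy-1-[2-(4-{[2-methoxy-5-(methoxycarbonyl)phenyl]oxy}phenyl)ethyl]dibenzo[b,d]furan-7-carboxylate  
Product: 20 methyl 3-methoxy-1-[2-(4-{[2-methoxy-5-(methoxycarbonyl)phenyl]oxy}phenyl)ethyl]dibenzo[b,d]furan-7-carboxylate  
Conditions: MeI, K2CO3, DMF, rt  
Reagents that add atoms: iodomethane, CI  
Why: Williamson methylation of the phenol; it caps the hydroxyl before hydride reduction, oxidation and the titanium-mediated coupling.

Step 12  
Reactants: 20 methyl 3-methoxy-1-[2-(4-{[2-methoxy-5-(methoxycarbonyl)phenyl]oxy}phenyl)ethyl]dibenzo[b,d]furan-7-carboxylate  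
Product: 21 [1-(2-{4-[5-(hydroxymethyl)-2-methoxyphenoxy]phenyl}ethyl)-3-methoxydibenzo[b,d]furan-7-yl]methanol  
Conditions: LiAlH4, THF, 0 °C  
Reagents that add atoms: none  
Why: Hydride reduction of both aryl esters to the benzylic alcohols; the ethers and the dibenzofuran are inert.

Step 13  
Reactants: 21 [1-(2-{4-[5-(hydroxymethyl)-2-methoxyphenoxy]phenyl}ethyl)-3-methoxydibenzo[b,d]furan-7-yl]methanol  
Product: 22 1-{2-[4-(5-formyl-2-methoxyphenoxy)phenyl]ethyl}-3-methoxydibenzo[b,d]furan-7-carbaldehyde  
Conditions: Dess–Martin periodinane, CH2Cl2, rt  
Reagents that add atoms: none  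
Why: Dess–Martin oxidation of the two primary benzylic alcohols stops at the aldehydes under neutral conditions.

Step 14  
Reactants: 22 1-{2-[4-(5-formyl-2-methoxyphenoxy)phenyl]ethyl}-3-methoxydibenzo[b,d]furan-7-carbaldehyde  
Product: 23 7,1'-didehydro-di-O-methylasterelin A (macrocyclic stilbene at the ring B–ring C bridge; drawn Z)  
Conditions: TiCl4, Zn, pyridine, THF, reflux, slow addition (high dilution)  
Reagents that add atoms: none  
Why: McMurry coupling: electron transfer from low-valent titanium gives ketyl radicals that couple to a titanium pinacolate, which is deoxygenated to the alkene. Slow addition at high dilution favours closure of the 18-membered ring over oligomerization, and both alkene geometries converge in step 15.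

Step 15  
Reactants: 23 7,1'-didehydro-di-O-methylasterelin A  
Product: 24 di-O-methyl asterelin A  
Conditions: H2 (1 atm), Pd/C, EtOAc/THF, rt  
Reagents that add atoms: none  
Why: Catalytic hydrogenation of the stilbene gives the saturated bibenzyl bridge; aryl ethers and the dibenzofuran are not hydrogenolysed under these conditions.

Step 16  
Reactants: 24 di-O-methyl asterelin A  
Product: 25 asterelin A  
Conditions: BBr3, CH2Cl2, −78 °C → rt; H2O  
Reagents that add atoms: none  
Why: Lewis-acid ether cleavage: bromide attacks the methyl carbon of each boron-complexed aryl methyl ether; the diaryl ether and the furan C–O bonds offer no alkyl carbon and should survive.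

## Compound list

1 | methyl 3-hydroxy-4-methoxybenzoate | COC(=O)c1ccc(OC)c(O)c1 | starting material  
2 | 4-fluorobenzaldehyde | O=Cc1ccc(F)cc1 | starting material  
3 | methyl 3-(4-formylphenoxy)-4-methoxybenzoate | COC(=O)c1ccc(OC)c(Oc2ccc(C=O)cc2)c1 | intermediate  
4 | 1-(triphenyl-λ5-phosphanylidene)propan-2-one | CC(=O)C=P(c1ccccc1)(c1ccccc1)c1ccccc1 | starting material  
5 | methyl 4-methoxy-3-{4-[(1E)-3-oxobut-1-en-1-yl]phenoxy}benzoate | COC(=O)c1ccc(OC)c(Oc2ccc(/C=C/C(C)=O)cc2)c1 | intermediate  
6 | methyl 4-methoxy-3-[4-(3-oxobutyl)phenoxy]benzoate | COC(=O)c1ccc(OC)c(Oc2ccc(CCC(C)=O)cc2)c1 | intermediate  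
7 | methyl 4-methoxy-3-[4-(3-{[(trifluoromethyl)sulfonyl]oxy}but-3-en-1-yl)phenoxy]benzoate | COC(=O)c1ccc(OC)c(Oc2ccc(CCC(=C)OS(=O)(=O)C(F)(F)F)cc2)c1 | intermediate  
8 | methyl 4-methoxy-3-{4-[3-(4,4,5,5-tetramethyl-1,3,2-dioxaborolan-2-yl)but-3-en-1-yl]phenoxy}benzoate | COC(=O)c1ccc(OC)c(Oc2ccc(CCC(=C)B3OC(C)(C)C(C)(C)O3)cc2)c1 | intermediate  
9 | dimethyl 2-hydroxyterephthalate | COC(=O)c1ccc(C(=O)OC)c(O)c1 | starting material  
10 | chloroacetone (1-chloropropan-2-one) | CC(=O)CCl | starting material  
11 | dimethyl 2-(2-oxopropoxy)terephthalate | COC(=O)c1ccc(C(=O)OC)c(OCC(C)=O)c1 | intermediate  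
12 | methyl 2-acetyl-3-hydroxy-1-benzofuran-6-carboxylate | CC(=O)c1oc2cc(C(=O)OC)ccc2c1O | intermediate  
13 | methyl 2-acetyl-3-{[(trifluoromethyl)sulfonyl]oxy}-1-benzofuran-6-carboxylate | CC(=O)c1oc2cc(C(=O)OC)ccc2c1OS(=O)(=O)C(F)(F)F | intermediate  
14 | methyl 2-acetyl-3-[4-(4-{[2-methoxy-5-(methoxycarbonyl)phenyl]oxy}phenyl)but-1-en-2-yl]-1-benzofuran-6-carboxylate | CC(=O)c1oc2cc(C(=O)OC)ccc2c1C(=C)CCc1ccc(Oc2cc(C(=O)OC)ccc2OC)cc1 | intermediate  
15 | methyl 3-[4-(4-{[2-methoxy-5-(methoxycarbonyl)phenyl]oxy}phenyl)but-1-en-2-yl]-2-(4,4,4-trifluoro-3-oxobutanoyl)-1-benzofuran-6-carboxylate | O=C(CC(=O)C(F)(F)F)c1oc2cc(C(=O)OC)ccc2c1C(=C)CCc1ccc(Oc2cc(C(=O)OC)ccc2OC)cc1 | intermediate  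
16 | methyl 2-(2-diazoacetyl)-3-[4-(4-{[2-methoxy-5-(methoxycarbonyl)phenyl]oxy}phenyl)but-1-en-2-yl]-1-benzofuran-6-carboxylate | [N-]=[N+]=CC(=O)c1oc2cc(C(=O)OC)ccc2c1C(=C)CCc1ccc(Oc2cc(C(=O)OC)ccc2OC)cc1 | intermediate  
17 | methyl 3-[4-(4-{[2-methoxy-5-(methoxycarbonyl)phenyl]oxy}phenyl)but-1-en-2-yl]-2-(2-oxoethenyl)-1-benzofuran-6-carboxylate (ketene) | O=C=Cc1oc2cc(C(=O)OC)ccc2c1C(=C)CCc1ccc(Oc2cc(C(=O)OC)ccc2OC)cc1 | intermediate  
18 | methyl 1-[2-(4-{[2-methoxy-5-(methoxycarbonyl)phenyl]oxy}phenyl)ethyl]-3-oxo-2,3-dihydrodibenzo[b,d]furan-7-carboxylate | O=C1C=C2Oc3cc(C(=O)OC)ccc3C2=C(CCc2ccc(Oc3cc(C(=O)OC)ccc3OC)cc2)C1 | intermediate  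
19 | methyl 3-hydroxy-1-[2-(4-{[2-methoxy-5-(methoxycarbonyl)phenyl]oxy}phenyl)ethyl]dibenzo[b,d]furan-7-carboxylate | Oc1cc(CCc2ccc(Oc3cc(C(=O)OC)ccc3OC)cc2)c2c(c1)oc1cc(C(=O)OC)ccc12 | intermediate  
20 | methyl 3-methoxy-1-[2-(4-{[2-methoxy-5-(methoxycarbonyl)phenyl]oxy}phenyl)ethyl]dibenzo[b,d]furan-7-carboxylate | COc1cc(CCc2ccc(Oc3cc(C(=O)OC)ccc3OC)cc2)c2c(c1)oc1cc(C(=O)OC)ccc12 | intermediate  
21 | [1-(2-{4-[5-(hydroxymethyl)-2-methoxyphenoxy]phenyl}ethyl)-3-methoxydibenzo[b,d]furan-7-yl]methanol | COc1cc(CCc2ccc(Oc3cc(CO)ccc3OC)cc2)c2c(c1)oc1cc(CO)ccc12 | intermediate  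
22 | 1-{2-[4-(5-formyl-2-methoxyphenoxy)phenyl]ethyl}-3-methoxydibenzo[b,d]furan-7-carbaldehyde | COc1cc(CCc2ccc(Oc3cc(C=O)ccc3OC)cc2)c2c(c1)oc1cc(C=O)ccc12 | intermediate  
23 | 7,1'-didehydro-di-O-methylasterelin A (Z-stilbene at the ring B–ring C bridge) | COc1cc2c3c(c1)oc1cc(ccc13)/C=C\c1ccc(OC)c(c1)Oc1ccc(cc1)CC2 | intermediate  
24 | di-O-methyl asterelin A | COc1cc2c3c(c1)oc1cc(ccc13)CCc1ccc(OC)c(c1)Oc1ccc(cc1)CC2 | intermediate  
25 | asterelin A | Oc1cc2c3c(c1)oc1cc(ccc13)CCc1ccc(O)c(c1)Oc1ccc(cc1)CC2 | target  

## Step count and least certain steps

Total step count: 16. Longest linear sequence: 14 steps (steps 1 to 5 and 8 to 16).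

Step 10 (key step).
- What may go wrong: the ketene may be lost to bimolecular processes (dimerization, acylation of phenol already formed, capture by adventitious water) if the electrocyclization, which must pass through a non-aromatic furan, is slower than assumed. Carbene addition to the neighbouring alkene may compete with the 1,2-shift, and the diazo group may undergo dipolar cycloaddition with that alkene if 16 is stored.
- Fallback (sets out from 16, comes back at 19): silver-catalysed Wolff rearrangement of 16 (PhCO2Ag, Et3N, THF/H2O) would trap the ketene with water as 2-{6-(methoxycarbonyl)-3-[4-(4-{[2-methoxy-5-(methoxycarbonyl)phenyl]oxy}phenyl)but-1-en-2-yl]-1-benzofuran-2-yl}acetic acid F1. Heating F1 with acetic anhydride and sodium acetate would close ring A through the mixed anhydride by acylation of the alkene terminus (the same C2–C3 bond, now a thermal ionic process) and give the aryl acetate methyl 3-acetoxy-1-[2-(4-{[2-methoxy-5-(methoxycarbonyl)phenyl]oxy}phenyl)ethyl]dibenzo[b,d]furan-7-carboxylate F2. Methanolysis (K2CO3, MeOH) would give 19.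

Step 14.
- What may go wrong: intermolecular coupling to oligomers and arrest at the pinacol stage, because the ring to be closed is strained by the rigid dibenzofuran; reduction of an aldehyde without coupling is also possible.
- Fallback (sets out from 21, comes back at 24): PBr3 would convert 21 into 7-(bromomethyl)-1-(2-{4-[5-(bromomethyl)-2-methoxyphenoxy]phenyl}ethyl)-3-methoxydibenzo[b,d]furan F3. Intramolecular Wurtz-type coupling (Na, tetraphenylethylene, THF, high dilution) would form the saturated CH2–CH2 bridge directly and give 24, so that steps 13 to 15 are bypassed. The mediator is too mild a reductant to attack the dibenzofuran, and a saturated bridge asks less of the ring-closing transition state than an alkene.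

Step 9.
- What may go wrong: Claisen-type attack of the ketone enolate on a methyl ester of a second molecule, incomplete trifluoroacetylation, and loss of diazoketone by intramolecular cycloaddition during concentration.
- Fallback (sets out from 9, comes back at 16; it replaces steps 6 to 9 by the carboxylic acid route): tert-butyl bromoacetate (K2CO3, DMF) would alkylate 9 to dimethyl 2-(2-tert-butoxy-2-oxoethoxy)terephthalate F4, which t-BuOK would close to 2-tert-butyl 6-methyl 3-hydroxy-1-benzofuran-2,6-dicarboxylate F5. Tf2O/pyridine would give the triflate 2-tert-butyl 6-methyl 3-{[(trifluoromethyl)sulfonyl]oxy}-1-benzofuran-2,6-dicarboxylate F6, and Suzuki coupling with 8 would give 2-tert-butyl 6-methyl 3-[4-(4-{[2-methoxy-5-(methoxycarbonyl)phenyl]oxy}phenyl)but-1-en-2-yl]-1-benzofuran-2,6-dicarboxylate F7. TMSOTf with 2,6-lutidine would cleave the tert-butyl ester under buffered conditions, which protect the alkene from protonation, by way of the trimethylsilyl ester F8, hydrolysed on work-up to 6-(methoxycarbonyl)-3-[4-(4-{[2-methoxy-5-(methoxycarbonyl)phenyl]oxy}phenyl)but-1-en-2-yl]-1-benzofuran-2-carboxylic acid F9. 1-Chloro-N,N,2-trimethylprop-1-en-1-amine would give the acid chloride F10 without free HCl, and acylation of trimethylsilyldiazomethane (MeCN/THF, 0 °C) would give 16.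

Step 8.
- What may go wrong: hydrolytic S–O cleavage of the electron-poor triflate by the aqueous base, which would return 12, and protodeboronation of the α-substituted alkenylboronate before transmetalation.
- Fallback (sets out from 7, comes back at 14): stannylation of 7 with Me3SnSnMe3 (Pd(PPh3)4, LiCl, dioxane) would give methyl 4-methoxy-3-{4-[3-(trimethylstannyl)but-3-en-1-yl]phenoxy}benzoate F11. Stille coupling of F11 with 13 (Pd(PPh3)4, CuI, LiCl, DMF), which needs neither base nor water, would give 14.

## Further compounds

F1 | step 10 | 2-{6-(methoxycarbonyl)-3-[4-(4-{[2-methoxy-5-(methoxycarbonyl)phenyl]oxy}phenyl)but-1-en-2-yl]-1-benzofuran-2-yl}acetic acid | OC(=O)Cc1oc2cc(C(=O)OC)ccc2c1C(=C)CCc1ccc(Oc2cc(C(=O)OC)ccc2OC)cc1  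
F2 | step 10 | methyl 3-acetoxy-1-[2-(4-{[2-methoxy-5-(methoxycarbonyl)phenyl]oxy}phenyl)ethyl]dibenzo[b,d]furan-7-carboxylate | CC(=O)Oc1cc(CCc2ccc(Oc3cc(C(=O)OC)ccc3OC)cc2)c2c(c1)oc1cc(C(=O)OC)ccc12  
F3 | step 14 | 7-(bromomethyl)-1-(2-{4-[5-(bromomethyl)-2-methoxyphenoxy]phenyl}ethyl)-3-methoxydibenzo[b,d]furan | COc1cc(CCc2ccc(Oc3cc(CBr)ccc3OC)cc2)c2c(c1)oc1cc(CBr)ccc12  
F4 | step 9 | dimethyl 2-(2-tert-butoxy-2-oxoethoxy)terephthalate | COC(=O)c1ccc(C(=O)OC)c(OCC(=O)OC(C)(C)C)c1  
F5 | step 9 | 2-tert-butyl 6-methyl 3-hydroxy-1-benzofuran-2,6-dicarboxylate | CC(C)(C)OC(=O)c1oc2cc(C(=O)OC)ccc2c1O  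
F6 | step 9 | 2-tert-butyl 6-methyl 3-{[(trifluoromethyl)sulfonyl]oxy}-1-benzofuran-2,6-dicarboxylate | CC(C)(C)OC(=O)c1oc2cc(C(=O)OC)ccc2c1OS(=O)(=O)C(F)(F)F  
F7 | step 9 | 2-tert-butyl 6-methyl 3-[4-(4-{[2-methoxy-5-(methoxycarbonyl)phenyl]oxy}phenyl)but-1-en-2-yl]-1-benzofuran-2,6-dicarboxylate | CC(C)(C)OC(=O)c1oc2cc(C(=O)OC)ccc2c1C(=C)CCc1ccc(Oc2cc(C(=O)OC)ccc2OC)cc1  
F8 | step 9 | 6-methyl 2-trimethylsilyl 3-[4-(4-{[2-methoxy-5-(methoxycarbonyl)phenyl]oxy}phenyl)but-1-en-2-yl]-1-benzofuran-2,6-dicarboxylate | C[Si](C)(C)OC(=O)c1oc2cc(C(=O)OC)ccc2c1C(=C)CCc1ccc(Oc2cc(C(=O)OC)ccc2OC)cc1  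
F9 | step 9 | 6-(methoxycarbonyl)-3-[4-(4-{[2-methoxy-5-(methoxycarbonyl)phenyl]oxy}phenyl)but-1-en-2-yl]-1-benzofuran-2-carboxylic acid | OC(=O)c1oc2cc(C(=O)OC)ccc2c1C(=C)CCc1ccc(Oc2cc(C(=O)OC)ccc2OC)cc1  
F10 | step 9 | methyl 2-(chlorocarbonyl)-3-[4-(4-{[2-methoxy-5-(methoxycarbonyl)phenyl]oxy}phenyl)but-1-en-2-yl]-1-benzofuran-6-carboxylate | ClC(=O)c1oc2cc(C(=O)OC)ccc2c1C(=C)CCc1ccc(Oc2cc(C(=O)OC)ccc2OC)cc1  
F11 | step 8 | methyl 4-methoxy-3-{4-[3-(trimethylstannyl)but-3-en-1-yl]phenoxy}benzoate | COC(=O)c1ccc(OC)c(Oc2ccc(CCC(=C)[Sn](C)(C)C)cc2)c1  
A1 | alternative 1 | di-O-methyl asterelin A (constitution of 24) | COc1cc2c3c(c1)oc1cc(ccc13)CCc1ccc(OC)c(c1)Oc1ccc(cc1)CC2  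
A2 | alternative 1 | 18-membered 2-hydroxybiaryl macrocycle (C4a hydroxyl free, C3 and C4' methoxy, ring B para-phenylene) | COc1cc2c(c(O)c1)-c1ccc(cc1)CCc1ccc(OC)c(c1)Oc1ccc(cc1)CC2  
A3 | alternative 2 | macrocyclic stilbene at the ring A–ring D bridge (drawn Z), di-O-methyl | c1cc2ccc1Oc1cc(ccc1OC)CCc1ccc3c(c1)oc1cc(OC)cc(/C=C\2)c13  
A4 | alternative 2 | 7-{2-[3-(4-formylphenoxy)-4-methoxyphenyl]ethyl}-3-methoxydibenzo[b,d]furan-1-carbaldehyde | O=Cc1ccc(cc1)Oc1cc(ccc1OC)CCc1ccc2c(c1)oc1cc(OC)cc(C=O)c12  
A5 | alternative 3 | macrocyclic stilbene at the ring B–ring C bridge (drawn Z; constitution of 23) | COc1cc2c3c(c1)oc1cc(ccc13)/C=C\c1ccc(OC)c(c1)Oc1ccc(cc1)CC2  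
A6 | alternative 3 | 19-membered dibenzylic sulfone (CH2–SO2–CH2 between C7 and C1') | COc1cc2c3c(c1)oc1cc(ccc13)CS(=O)(=O)Cc1ccc(OC)c(c1)Oc1ccc(cc1)CC2  
A7 | alternative 3 | 19-membered dibenzylic sulfide (CH2–S–CH2 between C7 and C1') | COc1cc2c3c(c1)oc1cc(ccc13)CSCc1ccc(OC)c(c1)Oc1ccc(cc1)CC2  
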